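**Plan**

1. Retrosynthesis: in each tetrahydrofuran ring the O–CH2 bond and the benzylic C–C(OH) bond are cut (O7–C8 and C5–C6 first, then O3–C4 and C1–C2; locants of 3,7-dioxabicyclo[3.3.0]octane). This leaves two aryl aldehydes and the chain C8–C1(OH)–C5(OH)–C4.
2. Enabling feature: this chain, two vicinal tertiary carbinols (C1, C5) each bearing one O–CH2 carbon (C8, C4), is the C2-symmetric skeleton of tartaric acid. At the carboxyl oxidation level C4 and C8 make C5–H and C1–H enolizable, and each lies 1,4 to the alkoxide that an aldol addition at the other carbinol carbon creates, so one aldol/lactonization event forms the C–C and the C–O bond of a ring.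
3. Forward: D-tartrate acetonide and O-tosylvanillin give ring A (C1, C2, O3, C4, C5) as a γ-lactone (step 2). A second aldol/lactonization closes ring B (C5, C6, O7, C8, C1) to a C2-symmetric bis-lactone (step 3). The lactones are reduced to ethers (steps 4, 5), then acetonide and tosyl groups are removed (steps 6, 7).
4. Stereochemistry: C1 and C5 are the two (S) centres of D-tartaric acid, with H replaced by C with retention because only cis-fused rings can close. C2 and C6 are set in the two aldol additions by the adjacent quaternary centre.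
5. Helpers removed later: carboxyl oxidation level at C4/C8, the acetonide ring on the 1,5-diol, tosyl groups on the phenols.

Key step: step 3

Remark: Ts = 4-methylbenzenesulfonyl. Vanillin and the (4S,5S)-acetonide 3 (from D-tartaric acid) are taken as commercial. The configuration at C2 and C6 is predicted from a transition-state argument and is the main uncertainty of the route.

**Route**

Step 1
Reactants: 1 vanillin
Product: 2 4-formyl-2-methoxyphenyl 4-methylbenzenesulfonate (O-tosylvanillin)
Conditions: TsCl, Et3N, DMAP (cat.), CH2Cl2, 0 °C → rt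
Reagents that add atoms: 4-methylbenzenesulfonyl chloride, Cc1ccc(cc1)S(=O)(=O)Cl
Why: Base-mediated O-sulfonylation of the phenol; the electron-poor sulfonate tolerates enolates and hydrides and later keeps the benzylic C–O bonds from ionizing under acid.

Step 2
Reactants: 3 dimethyl (4S,5S)-2,2-dimethyl-1,3-dioxolane-4,5-dicarboxylate; 2 O-tosylvanillin
Product: 6 methyl (3aS,6R,6aS)-6-(3-methoxy-4-tosyloxyphenyl)-2,2-dimethyl-4-oxotetrahydrofuro[3,4-d][1,3]dioxole-6a-carboxylate (mono-lactone; aryl cis to the acetal oxygen on C6a), via lithium enolate 4 (not isolated), via lithium aldolate 5 (not isolated)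
Conditions: LiN(i-Pr)2 (1.05 equiv), THF/DMPU, −78 °C, 10 min; 2, −78 → −20 °C; AcOH
Reagents that add atoms: none
Why: Tandem ester-enolate aldol addition and 5-exo-trig lactonization (the lactone-forming stage of a Stobbe condensation, here with no α-hydrogen left for ring-opening elimination): the aldol step is reversible and only the adduct with the new C1–C2 bond cis to the ester on C5 can lactonize, so C1 is fixed with retention of the tartrate configuration, while C2 should be set by an extended transition state in which the aryl group avoids that ester and ends cis to the acetal oxygen on C1.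

Step 3
Reactants: 6 mono-lactone; 2 O-tosylvanillin
Product: 9 (1S,2R,5S,6R)-2,6-bis(3-methoxy-4-tosyloxyphenyl)-1,5-(isopropylidenedioxy)-3,7-dioxabicyclo[3.3.0]octane-4,8-dione (C2-symmetric bis-lactone), via lithium enolate 7 (not isolated), via lithium aldolate 8 (not isolated)
Conditions: LiN(i-Pr)2 (1.05 equiv), THF/DMPU, −78 °C; 2, −78 → 0 °C; AcOH
Reagents that add atoms: none
Why: The base removes the only α-hydrogen of 6 (C5–H, next to the lactone C4=O) to give the bicyclic enolate 7, whose C5 adds to the aldehyde carbon of 2 (new C5–C6 bond), and the lithium alkoxide 8 then attacks the ester carbon on C1 (new O7–C8 bond) with loss of methoxide. The closest known reaction type is the tandem ester-enolate aldol addition/γ-lactonization of succinate-type diesters and the aldol chemistry of tartrate acetal enolates. Ring B closes by a 5-exo-trig acyl substitution. C5 is controlled by ring fusion: the enolate carbon is shared by the dioxolane and ring A, so the aldehyde can only enter on the face that keeps this 5/5 fusion cis, which is the face carrying the C1 ester and so puts the new alkoxide within reach of it. C6 should be set in the addition, with the aryl group in the one quadrant not flanked by the upright C1 ester and the aldehyde C=O anti to the enolate C=C (extended transition state, favoured by DMPU), which after closure leaves aryl cis to the acetal oxygen on C5 as in the C2-symmetric product. The step needs addition to outrun β-elimination of the acetal oxygen on C1, which the ring disfavours by holding that C–O bond near the enolate plane, and it needs complete conversion, which the irreversible lactonization secures by draining the reversible aldol equilibrium.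

Step 4
Reactants: 9 bis-lactone
Product: 10 (1S,2R,5S,6R)-2,6-bis(3-methoxy-4-tosyloxyphenyl)-1,5-(isopropylidenedioxy)-3,7-dioxabicyclo[3.3.0]octane-4,8-diol (bis-lactol, mixture of anomers)
Conditions: i-Bu2AlH (3 equiv), CH2Cl2, −78 °C; aq. KNaC4H4O6 (Rochelle salt)
Reagents that add atoms: none
Why: Partial reduction of γ-lactones to lactols through tetrahedral aluminates that are stable at −78 °C; aryl sulfonates and the ketal are inert to the hydride at this temperature.

Step 5
Reactants: 10 bis-lactol
Product: 11 (1S,2R,5S,6R)-2,6-bis(3-methoxy-4-tosyloxyphenyl)-1,5-(isopropylidenedioxy)-3,7-dioxabicyclo[3.3.0]octane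
Conditions: Et3SiH, BF3·OEt2, CH2Cl2, −78 → −30 °C
Reagents that add atoms: none
Why: Ionic hydrogenation of the lactols (silane reduction of the cyclic oxocarbenium ions) turns C4 and C8 into CH2 without touching a stereocentre, and the sulfonate-deactivated aryl rings disfavour competing ionization of the benzylic C–O bonds.

Step 6
Reactants: 11 bis-ether acetonide
Product: 12 (1S,2R,5S,6R)-2,6-bis(3-methoxy-4-tosyloxyphenyl)-3,7-dioxabicyclo[3.3.0]octane-1,5-diol
Conditions: CF3CO2H/H2O (4:1), 0 °C → rt
Reagents that add atoms: none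
Why: Acid-catalysed hydrolysis of the isopropylidene ketal; the benzylic ethers still carry electron-poor aryl groups and should not epimerize.

Step 7
Reactants: 12 diol bis-tosylate
Product: 13 prinsepiol, (1S,2R,5S,6R)-2,6-bis(4-hydroxy-3-methoxyphenyl)-3,7-dioxabicyclo[3.3.0]octane-1,5-diol
Conditions: KOH, H2O/1,4-dioxane (1:1), 70 °C; aq. HCl to pH 5
Reagents that add atoms: none
Why: Alkaline hydrolysis of the aryl sulfonates by attack of hydroxide at sulfur; the alcohol-free medium avoids an alkyl tosylate that could O-alkylate the phenoxide.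

**Compound list**

1 | vanillin (4-hydroxy-3-methoxybenzaldehyde) | COc1cc(C=O)ccc1O | starting material
2 | 4-formyl-2-methoxyphenyl 4-methylbenzenesulfonate | COc1cc(C=O)ccc1OS(=O)(=O)c1ccc(C)cc1 | intermediate
3 | dimethyl (4S,5S)-2,2-dimethyl-1,3-dioxolane-4,5-dicarboxylate (dimethyl 2,3-O-isopropylidene-D-tartrate) | COC(=O)[C@H]1OC(C)(C)O[C@@H]1C(=O)OC | starting material
4 | lithium enolate of 3 (one ester enolized, (S) centre at C5 intact; not isolated) | COC(=O)[C@H]1OC(C)(C)OC1=C([O-])OC.[Li+] | intermediate
5 | lithium alkoxide of dimethyl (4S,5S)-4-[(R)-hydroxy(3-methoxy-4-tosyloxyphenyl)methyl]-2,2-dimethyl-1,3-dioxolane-4,5-dicarboxylate (not isolated) | [O-][C@H](c2ccc(OS(=O)(=O)c3ccc(C)cc3)c(OC)c2)[C@]1(C(=O)OC)OC(C)(C)O[C@@H]1C(=O)OC.[Li+] | intermediate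
6 | methyl (3aS,6R,6aS)-6-(3-methoxy-4-tosyloxyphenyl)-2,2-dimethyl-4-oxotetrahydrofuro[3,4-d][1,3]dioxole-6a-carboxylate (cis-fused; aryl cis to the acetal O on C6a, trans to the ester) | COc1cc([C@H]2OC(=O)[C@H]3OC(C)(C)O[C@@]23C(=O)OC)ccc1OS(=O)(=O)c1ccc(C)cc1 | intermediate
7 | lithium enolate of 6 (lactone enolate at the ring-fusion carbon; not isolated) | COc1cc([C@H]2OC([O-])=C3OC(C)(C)O[C@@]23C(=O)OC)ccc1OS(=O)(=O)c1ccc(C)cc1.[Li+] | intermediate
8 | lithium alkoxide of the aldol adduct of 7 with 2 (new (R)-carbinol on the ring-fusion carbon, cis to the ester; not isolated) | COc1cc([C@H]2OC(=O)[C@@]3([C@H]([O-])c4ccc(OS(=O)(=O)c5ccc(C)cc5)c(OC)c4)OC(C)(C)O[C@@]23C(=O)OC)ccc1OS(=O)(=O)c1ccc(C)cc1.[Li+] | intermediate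
9 | (1S,2R,5S,6R)-2,6-bis(3-methoxy-4-tosyloxyphenyl)-1,5-(isopropylidenedioxy)-3,7-dioxabicyclo[3.3.0]octane-4,8-dione | COc1cc([C@H]2OC(=O)[C@]3(O4)[C@@H](c5ccc(OS(=O)(=O)c6ccc(C)cc6)c(OC)c5)OC(=O)[C@]23OC4(C)C)ccc1OS(=O)(=O)c1ccc(C)cc1 | intermediate
10 | (1S,2R,5S,6R)-2,6-bis(3-methoxy-4-tosyloxyphenyl)-1,5-(isopropylidenedioxy)-3,7-dioxabicyclo[3.3.0]octane-4,8-diol (anomer mixture) | COc1cc([C@H]2OC(O)[C@]3(O4)[C@@H](c5ccc(OS(=O)(=O)c6ccc(C)cc6)c(OC)c5)OC(O)[C@]23OC4(C)C)ccc1OS(=O)(=O)c1ccc(C)cc1 | intermediate
11 | (1S,2R,5S,6R)-2,6-bis(3-methoxy-4-tosyloxyphenyl)-1,5-(isopropylidenedioxy)-3,7-dioxabicyclo[3.3.0]octane | COc1cc([C@H]2OC[C@]3(O4)[C@@H](c5ccc(OS(=O)(=O)c6ccc(C)cc6)c(OC)c5)OC[C@]23OC4(C)C)ccc1OS(=O)(=O)c1ccc(C)cc1 | intermediate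
12 | (1S,2R,5S,6R)-2,6-bis(3-methoxy-4-tosyloxyphenyl)-3,7-dioxabicyclo[3.3.0]octane-1,5-diol | COc1cc([C@H]2OC[C@]3(O)[C@@H](c4ccc(OS(=O)(=O)c5ccc(C)cc5)c(OC)c4)OC[C@]23O)ccc1OS(=O)(=O)c1ccc(C)cc1 | intermediate
13 | prinsepiol, (1S,2R,5S,6R)-2,6-bis(4-hydroxy-3-methoxyphenyl)-3,7-dioxabicyclo[3.3.0]octane-1,5-diol | COc1cc([C@H]2OC[C@]3(O)[C@@H](c4ccc(O)c(OC)c4)OC[C@]23O)ccc1O | target

**Totals and risks**

Total steps: 7. Longest linear sequence: 7 steps (1 → 13); 6 steps from 3.

Steps most likely to fail:

Step 3 (key step). The addition may show poor facial selectivity at the new benzylic carbon C6, or enolate 7 may be lost by β-elimination of the acetal oxygen before it adds. The fallback runs from 6 to 9. Enolate 7 is treated with 2 as before but quenched with AcOH at −78 °C before ring closure, to give hydroxy ester F1 (both carbinol epimers). Oxidation with Dess–Martin periodinane gives aryl ketone F2. Reduction with LiBH(s-Bu)3 in THF at −78 °C should follow the Felkin–Anh model (acetal C–O anti to the hydride, which passes the flat lactone carbonyl and not quaternary C1) to give lithium alkoxide 8, and warming closes it to 9. The benzylic centre is then set by hydride delivery and not in the C–C bond-forming event.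

Step 2. Enolate 4 may fragment by β-elimination before it is trapped, or the addition may stop at an adduct that cannot close and does not revert.

Step 5. The Lewis acid may open the ketal reductively or ionize a benzylic C–O bond. The fallback runs from 9 to 11 and bypasses 10. LiBH4 in THF reduces both lactones to tetraol F3. A double Mitsunobu cyclodehydration (PPh3, DIAD, THF, 0 °C → rt) activates the two primary hydroxyls, so the benzylic hydroxyls close both rings with retention at C2 and C6.

**Further compounds**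

F1 | step 3 | methyl (3aS,6R,6aS)-3a-[hydroxy(3-methoxy-4-tosyloxyphenyl)methyl]-6-(3-methoxy-4-tosyloxyphenyl)-2,2-dimethyl-4-oxotetrahydrofuro[3,4-d][1,3]dioxole-6a-carboxylate (carbinol epimers) | COc1cc([C@H]2OC(=O)[C@@]3(C(O)c4ccc(OS(=O)(=O)c5ccc(C)cc5)c(OC)c4)OC(C)(C)O[C@@]23C(=O)OC)ccc1OS(=O)(=O)c1ccc(C)cc1
F2 | step 3 | methyl (3aR,6R,6aS)-3a-(3-methoxy-4-tosyloxybenzoyl)-6-(3-methoxy-4-tosyloxyphenyl)-2,2-dimethyl-4-oxotetrahydrofuro[3,4-d][1,3]dioxole-6a-carboxylate | COc1cc([C@H]2OC(=O)[C@@]3(C(=O)c4ccc(OS(=O)(=O)c5ccc(C)cc5)c(OC)c4)OC(C)(C)O[C@@]23C(=O)OC)ccc1OS(=O)(=O)c1ccc(C)cc1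
F3 | step 5 | (4S,5S)-4,5-bis(hydroxymethyl)-4,5-bis[(R)-hydroxy(3-methoxy-4-tosyloxyphenyl)methyl]-2,2-dimethyl-1,3-dioxolane (tetraol) | O[C@H](c1ccc(OS(=O)(=O)c2ccc(C)cc2)c(OC)c1)[C@]1(CO)OC(C)(C)O[C@@]1(CO)[C@H](O)c1ccc(OS(=O)(=O)c2ccc(C)cc2)c(OC)c1
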